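A direct plan would buy both benzene rings: the protected catechol-ring phenol A1 would displace fluoride from benzyl 6-fluoro-3-formyl-2-methoxybenzoate A2 (SNAr) to give diaryl ether aldehyde A3, a chiral methallylborane would add the side chain to give homoallylic alcohol A4, and desilylation and hydrogenation of A4 would finish.
Its weakest steps would be:
(a) the SNAr union, since a phenoxide with two ortho substituents would have to attack a carbon flanked by an ester, in hot carbonate, with a free aldehyde present;
(b) the methallylation that gives A4, since the only stereocentre would be set late, on the most advanced intermediate, by a stoichiometric borane of uncertain selectivity for ortho-alkoxybenzaldehydes;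
(c) the final hydrogenation, since it would have to saturate an alkene and cleave two benzyl groups yet spare two benzylic C–O bonds, one of them the electron-rich stereocentre.

**Plan of the new route**

Ring A is the benzoic acid ring (C1 carries CO2H, C2 OMe, C3 the side chain, C6 the ether oxygen); ring B is the catechol-derived ring.
The retrosynthesis cuts ring A, not the diaryl ether: bonds C1–C2 and C3–C4 are cut in a pyrone Diels–Alder sense, and O–C6 one stage earlier as a vinylic substitution on an open-chain chloroethylidene malonate.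
Ring B is an arene from the start; ring A arises last, from a 4-aryloxy-2-pyrone-3-carboxylate (C1, C6, C5, C4 and the carboxyl) and the ketene acetal of a β-hydroxy ester (C2, C3 and the side chain).
The feature that allows this: C1 of ring A lies between two oxygen-bearing carbons (C2–OMe, C6–OAr), C4 and C5 carry only hydrogen, and the carbinol carbon on C3 is β to C2, so a β-hydroxy ester is written into the ring.
No SNAr occurs, the stereocentre comes first from a catalytic hydrogenation of a β-keto ester, and allyl and silyl groups replace every benzyl group, so nothing is hydrogenated at the end.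

Key step: step 11

Remark on the chemistry: the silyl ketene acetal of step 10 is assumed to form as a mixture of double-bond isomers and the two cycloaddition intermediates of step 11 as mixtures of diastereomers; all of these stereo-elements are erased when ring A becomes aromatic and are left undefined in the SMILES.

**Route**

Step 1
Reactants: 1 2-hydroxy-3-methoxy-5-methylbenzaldehyde
Product: 3 2,3-dihydroxy-5-methylbenzaldehyde, via cyclic bromoborate 2 (not isolated)
Conditions: BBr3, CH2Cl2, −78 °C → rt; then H2O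
Reagents that add atoms: none
Why: Lewis-acid cleavage of the aryl methyl ether (BBr3 demethylation) is standard for ortho-vanillins, the neighbouring phenol closes a cyclic borate and the aldehyde should survive.

Step 2
Reactants: 3 2,3-dihydroxy-5-methylbenzaldehyde
Product: 5 3-(allyloxy)-2-hydroxy-5-methylbenzaldehyde, via disodium catecholate 4 (not isolated)
Conditions: NaH (2.2 equiv), DMSO, rt; then allyl bromide (1.0 equiv); 1 M HCl work-up
Reagents that add atoms: allyl bromide C=CCBr
Why: Williamson etherification of the dianion should go at O-3, whose phenoxide is not stabilised by the ortho-formyl group and is the more nucleophilic one.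

Step 3
Reactants: 5 3-(allyloxy)-2-hydroxy-5-methylbenzaldehyde
Product: 6 2-(allyloxy)-6-(hydroxymethyl)-4-methylphenol
Conditions: NaBH4, MeOH/THF, 0 °C
Reagents that add atoms: none
Why: Borohydride reduction of the aryl aldehyde should leave phenol and allyl ether untouched.

Step 4
Reactants: 6 2-(allyloxy)-6-(hydroxymethyl)-4-methylphenol
Product: 7 2-(allyloxy)-4-methyl-6-{[(triisopropylsilyl)oxy]methyl}phenol
Conditions: i-Pr3SiCl (1.05 equiv), imidazole, DMF, 0 °C
Reagents that add atoms: chlorotriisopropylsilane CC(C)[Si](Cl)(C(C)C)C(C)C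
Why: Silylation of the primary benzylic alcohol should be far faster than that of a phenol flanked by two ortho substituents (selective O-silylation).

Step 5
Reactants: 8 diallyl malonate
Product: 9 diallyl 2-acetylmalonate
Conditions: MgCl2 (1.0 equiv), Et3N (2.0 equiv), MeCN, 0 °C; AcCl; 1 M HCl work-up
Reagents that add atoms: acetyl chloride CC(=O)Cl
Why: Magnesium-mediated C-acylation of a malonate should stop at the mono-acyl stage, because the product is held as its magnesium chelate.

Step 6
Reactants: 9 diallyl 2-acetylmalonate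
Product: 11 diallyl 2-(1-chloroethylidene)malonate, via enol dichlorophosphate 10 (not isolated)
Conditions: POCl3, Bu3N, toluene, 80 °C
Reagents that add atoms: phosphoryl chloride O=P(Cl)(Cl)Cl
Why: The enol of the tricarbonyl compound is phosphorylated and the phosphate is displaced by chloride (addition–elimination), the known route to 1-chloroalkylidene malonates.

Step 7
Reactants: 7 2-(allyloxy)-4-methyl-6-{[(triisopropylsilyl)oxy]methyl}phenol; 11 diallyl 2-(1-chloroethylidene)malonate
Product: 12 diallyl 2-{1-[2-(allyloxy)-4-methyl-6-{[(triisopropylsilyl)oxy]methyl}phenoxy]ethylidene}malonate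
Conditions: K2CO3, MeCN, rt → 50 °C
Reagents that add atoms: none
Why: Nucleophilic vinylic substitution (addition–elimination) at a carbon β to two esters is far easier than any substitution on a haloarene, so even this hindered phenoxide should add, and the C–O bond of the later diaryl ether is made before ring A exists.

Step 8
Reactants: 12 diallyl 2-{1-[2-(allyloxy)-4-methyl-6-{[(triisopropylsilyl)oxy]methyl}phenoxy]ethylidene}malonate
Product: 14 allyl 4-[2-(allyloxy)-4-methyl-6-{[(triisopropylsilyl)oxy]methyl}phenoxy]-2-oxo-2H-pyran-3-carboxylate, via dienamine 13 (not isolated)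
Conditions: Me2NCH(Ot-Bu)2 (1.5 equiv), toluene, 80 °C; then AcOH, H2O, THF, rt
Reagents that add atoms: N,N-dimethylformamide di-tert-butyl acetal CN(C)C(OC(C)(C)C)OC(C)(C)C; water O
Why: The methyl group, vinylogous to two esters, should condense with the formamide acetal (the tert-butyl acetal frees only tert-butanol, which cannot displace the aryloxy group), and aqueous acid should hydrolyse the enamine to an enol that lactonises onto one ester, the sequence that turns 1-alkoxyethylidene malonates into 4-alkoxy-2-oxo-2H-pyran-3-carboxylates.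

Step 9
Reactants: 15 methyl 5-methyl-3-oxohexanoate
Product: 16 methyl (3S)-3-hydroxy-5-methylhexanoate
Conditions: H2 (50 atm), RuCl2[(S)-BINAP] (0.1 mol %), MeOH, 50 °C
Reagents that add atoms: none
Why: Noyori asymmetric hydrogenation of a β-keto ester; hydride is delivered to the ester-chelated ketone on the face fixed by (S)-BINAP, which should give the (S)-alcohol, the only stereocentre of the target.

Step 10
Reactants: 16 methyl (3S)-3-hydroxy-5-methylhexanoate
Product: 18 (3S)-1-methoxy-5-methyl-1,3-bis[(trimethylsilyl)oxy]hex-1-ene, via dilithium alkoxide enolate 17 (not isolated)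
Conditions: LiN(i-Pr)2 (2.2 equiv), THF, −78 → −30 °C; Me3SiCl (2.5 equiv), −78 °C → rt; filtration under argon, used crude
Reagents that add atoms: chlorotrimethylsilane C[Si](C)(C)Cl
Why: Double deprotonation as in the Fráter–Seebach alkylation makes the alkoxide first, so the enolate cannot eliminate the β-oxygen, and O-silylation of both oxygens should give the silyl ketene acetal without touching the stereocentre.

Step 11
Reactants: 14 allyl 4-[2-(allyloxy)-4-methyl-6-{[(triisopropylsilyl)oxy]methyl}phenoxy]-2-oxo-2H-pyran-3-carboxylate; 18 (3S)-1-methoxy-5-methyl-1,3-bis[(trimethylsilyl)oxy]hex-1-ene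
Product: 22 allyl 6-[2-(allyloxy)-6-(hydroxymethyl)-4-methylphenoxy]-2-hydroxy-3-[(1S)-1-hydroxy-3-methylbutyl]benzoate, via bridged lactone 19 (not isolated), via cyclohexadiene ketal 20 (not isolated), via aryl silyl ether 21 (not isolated)
Conditions: 18 (2.5 equiv), toluene, 95 °C, sealed tube; then Bu4NF, AcOH (1:1), THF, 0 °C → rt
Reagents that add atoms: none
Why: Inverse-electron-demand Diels–Alder reaction of the electron-poor diene of 2-pyrone 14 (C3=C4–C5=C6, lowered by the lactone carbonyl and the C3 ester) with the electron-rich ketene acetal 18 should give bridged lactone 19, which loses CO2 by cycloreversion (20) and then methanol by 1,2-elimination (21), and buffered fluoride in the same flask removes the three silyl groups. The closest known reaction is the aryl annulation of 3-carbomethoxy-2-pyrones with 1,1-dimethoxyethylene, which gives 2-methoxybenzoates with the same orientation. Ring A is closed by the [4+2] cycloaddition, which forms its C1–C2 and C3–C4 bonds at once, and is made aromatic by the two eliminations. No lasting stereocentre is created, since the four sp3 centres of 19 and 20 vanish on aromatisation, and the (S)-carbinol from step 9 is carried through as a silyl ether that no reagent touches. The step needs one regiochemistry, secured by polarisation and shielding: the nucleophilic carbon of 18 (the former ester α-carbon) bonds to the unsubstituted C6 of 14, the terminus vinylogous to both carbonyls, and the acetal carbon to C3, while C4 is deactivated by oxygen donation and screened by an aryloxy group with two ortho substituents. If part of 20 loses trimethylsilanol instead of methanol, desilylation gives 23, the product of step 12, so both channels converge.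

Step 12
Reactants: 22 allyl 6-[2-(allyloxy)-6-(hydroxymethyl)-4-methylphenoxy]-2-hydroxy-3-[(1S)-1-hydroxy-3-methylbutyl]benzoate
Product: 23 allyl 6-[2-(allyloxy)-6-(hydroxymethyl)-4-methylphenoxy]-3-[(1S)-1-hydroxy-3-methylbutyl]-2-methoxybenzoate
Conditions: MeI, K2CO3, DMF, rt → 40 °C
Reagents that add atoms: iodomethane CI
Why: Williamson O-methylation should take place only at the phenol, the one hydroxyl that carbonate can deprotonate, and leave both alcohols and the allyl ester alone.

Step 13
Reactants: 23 allyl 6-[2-(allyloxy)-6-(hydroxymethyl)-4-methylphenoxy]-3-[(1S)-1-hydroxy-3-methylbutyl]-2-methoxybenzoate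
Product: 24 6-[2-hydroxy-6-(hydroxymethyl)-4-methylphenoxy]-3-[(1S)-1-hydroxy-3-methylbutyl]-2-methoxybenzoic acid
Conditions: Pd(PPh3)4 (5 mol %), morpholine (10 equiv), THF, rt; aqueous citric acid work-up
Reagents that add atoms: none
Why: Tsuji–Trost deallylation: zerovalent palladium ionises both the allyl ester and the aryl allyl ether to π-allyl complexes that morpholine captures, under neutral conditions that should not affect the benzylic alcohols or the stereocentre and that cleave the hindered ester at its O–allyl bond.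

**Compound list**

1 | 2-hydroxy-3-methoxy-5-methylbenzaldehyde | Cc1cc(C=O)c(O)c(OC)c1 | starting material
2 | 2-bromo-6-methyl-1,3,2-benzodioxaborole-4-carbaldehyde (cyclic bromoborate) | Cc1cc(C=O)c2OB(Br)Oc2c1 | intermediate (not isolated)
3 | 2,3-dihydroxy-5-methylbenzaldehyde | Cc1cc(C=O)c(O)c(O)c1 | intermediate
4 | disodium 3-formyl-5-methylbenzene-1,2-diolate | Cc1cc(C=O)c([O-])c([O-])c1.[Na+].[Na+] | intermediate (not isolated)
5 | 3-(allyloxy)-2-hydroxy-5-methylbenzaldehyde | Cc1cc(C=O)c(O)c(OCC=C)c1 | intermediate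
6 | 2-(allyloxy)-6-(hydroxymethyl)-4-methylphenol | Cc1cc(CO)c(O)c(OCC=C)c1 | intermediate
7 | 2-(allyloxy)-4-methyl-6-{[(triisopropylsilyl)oxy]methyl}phenol | Cc1cc(CO[Si](C(C)C)(C(C)C)C(C)C)c(O)c(OCC=C)c1 | intermediate
8 | diallyl malonate | C=CCOC(=O)CC(=O)OCC=C | starting material
9 | diallyl 2-acetylmalonate (largely enolised) | CC(=O)C(C(=O)OCC=C)C(=O)OCC=C | intermediate
10 | diallyl 2-{1-[(dichlorophosphoryl)oxy]ethylidene}malonate | CC(OP(=O)(Cl)Cl)=C(C(=O)OCC=C)C(=O)OCC=C | intermediate (not isolated)
11 | diallyl 2-(1-chloroethylidene)malonate | CC(Cl)=C(C(=O)OCC=C)C(=O)OCC=C | intermediate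
12 | diallyl 2-{1-[2-(allyloxy)-4-methyl-6-{[(triisopropylsilyl)oxy]methyl}phenoxy]ethylidene}malonate | CC(Oc1c(OCC=C)cc(C)cc1CO[Si](C(C)C)(C(C)C)C(C)C)=C(C(=O)OCC=C)C(=O)OCC=C | intermediate
13 | diallyl 2-{(2E)-1-[2-(allyloxy)-4-methyl-6-{[(triisopropylsilyl)oxy]methyl}phenoxy]-3-(dimethylamino)prop-2-en-1-ylidene}malonate | CN(C)/C=C/C(Oc1c(OCC=C)cc(C)cc1CO[Si](C(C)C)(C(C)C)C(C)C)=C(C(=O)OCC=C)C(=O)OCC=C | intermediate (not isolated)
14 | allyl 4-[2-(allyloxy)-4-methyl-6-{[(triisopropylsilyl)oxy]methyl}phenoxy]-2-oxo-2H-pyran-3-carboxylate | O=C1OC=CC(Oc2c(OCC=C)cc(C)cc2CO[Si](C(C)C)(C(C)C)C(C)C)=C1C(=O)OCC=C | intermediate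
15 | methyl 5-methyl-3-oxohexanoate | CC(C)CC(=O)CC(=O)OC | starting material
16 | methyl (3S)-3-hydroxy-5-methylhexanoate | CC(C)C[C@H](O)CC(=O)OC | intermediate
17 | dilithium (3S)-1-methoxy-5-methylhex-1-ene-1,3-diolate | CC(C)C[C@H]([O-])C=C([O-])OC.[Li+].[Li+] | intermediate (not isolated)
18 | (3S)-1-methoxy-5-methyl-1,3-bis[(trimethylsilyl)oxy]hex-1-ene | CC(C)C[C@H](O[Si](C)(C)C)C=C(OC)O[Si](C)(C)C | intermediate
19 | allyl 5-[2-(allyloxy)-4-methyl-6-{[(triisopropylsilyl)oxy]methyl}phenoxy]-8-methoxy-7-{(1S)-3-methyl-1-[(trimethylsilyl)oxy]butyl}-3-oxo-8-[(trimethylsilyl)oxy]-2-oxabicyclo[2.2.2]oct-5-ene-4-carboxylate (diastereomer mixture) | O=C1OC2C=C(Oc3c(OCC=C)cc(C)cc3CO[Si](C(C)C)(C(C)C)C(C)C)C1(C(=O)OCC=C)C(OC)(O[Si](C)(C)C)C2[C@@H](O[Si](C)(C)C)CC(C)C | intermediate (not isolated)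
20 | allyl 2-[2-(allyloxy)-4-methyl-6-{[(triisopropylsilyl)oxy]methyl}phenoxy]-6-methoxy-5-{(1S)-3-methyl-1-[(trimethylsilyl)oxy]butyl}-6-[(trimethylsilyl)oxy]cyclohexa-1,3-diene-1-carboxylate (diastereomer mixture) | C=CCOC(=O)C1=C(Oc2c(OCC=C)cc(C)cc2CO[Si](C(C)C)(C(C)C)C(C)C)C=CC([C@@H](O[Si](C)(C)C)CC(C)C)C1(OC)O[Si](C)(C)C | intermediate (not isolated)
21 | allyl 6-[2-(allyloxy)-4-methyl-6-{[(triisopropylsilyl)oxy]methyl}phenoxy]-3-{(1S)-3-methyl-1-[(trimethylsilyl)oxy]butyl}-2-[(trimethylsilyl)oxy]benzoate | C=CCOC(=O)c1c(O[Si](C)(C)C)c([C@@H](O[Si](C)(C)C)CC(C)C)ccc1Oc1c(OCC=C)cc(C)cc1CO[Si](C(C)C)(C(C)C)C(C)C | intermediate (not isolated)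
22 | allyl 6-[2-(allyloxy)-6-(hydroxymethyl)-4-methylphenoxy]-2-hydroxy-3-[(1S)-1-hydroxy-3-methylbutyl]benzoate | C=CCOC(=O)c1c(O)c([C@@H](O)CC(C)C)ccc1Oc1c(OCC=C)cc(C)cc1CO | intermediate
23 | allyl 6-[2-(allyloxy)-6-(hydroxymethyl)-4-methylphenoxy]-3-[(1S)-1-hydroxy-3-methylbutyl]-2-methoxybenzoate | C=CCOC(=O)c1c(OC)c([C@@H](O)CC(C)C)ccc1Oc1c(OCC=C)cc(C)cc1CO | intermediate
24 | 6-[2-hydroxy-6-(hydroxymethyl)-4-methylphenoxy]-3-[(1S)-1-hydroxy-3-methylbutyl]-2-methoxybenzoic acid | COc1c([C@@H](O)CC(C)C)ccc(Oc2c(O)cc(C)cc2CO)c1C(=O)O | target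

**Step count and risk**

Total: 13 steps. Longest linear sequence: 9 steps (steps 1, 2, 3, 4, 7, 8, 11, 12, 13).

Steps most likely to fail:

Step 11 (key step). The branched substituent on the nucleophilic carbon of 18 may slow the cycloaddition, so that conjugate attack at C4 of 14 with loss of the aryloxide, or thermal silyl migration in 18, takes over. The fallback sets out from 14 and returns at 22; it makes the two-carbon partner linear and takes it from the chiral pool. Commercial ethyl (2S)-2-hydroxy-4-methylpentanoate F1, whose stereocentre is the carbinol of the target, would be silylated (t-BuMe2SiCl, imidazole) to ethyl (2S)-2-{[tert-butyl(dimethyl)silyl]oxy}-4-methylpentanoate F2. Ynolate formation as in the Kowalski ester homologation (CH2Br2 and lithium 2,2,6,6-tetramethylpiperidide at −78 °C, then LiN(SiMe3)2 and n-BuLi; the carbinol carbon migrates with retention) and O-silylation with i-Pr3SiOTf would give (3S)-3-{[tert-butyl(dimethyl)silyl]oxy}-5-methyl-1-[(triisopropylsilyl)oxy]hex-1-yne F3. Cycloaddition of F3 to 14 (toluene, 80 °C) would place its sp carbon on C6 of the pyrone, and loss of CO2 would give the arene without any elimination step, allyl 6-[2-(allyloxy)-4-methyl-6-{[(triisopropylsilyl)oxy]methyl}phenoxy]-3-[(1S)-1-{[tert-butyl(dimethyl)silyl]oxy}-3-methylbutyl]-2-[(triisopropylsilyl)oxy]benzoate F4. Bu4NF/AcOH would then remove its three silyl groups and give 22.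

Step 8. The aryloxy group on the doubly activated vinylic carbon may be displaced during the condensation or hydrolysed during ring closure, or the methyl group may condense too slowly. The fallback sets out from 8, uses 7 and returns at 14; it closes the pyrone ring before ring B is attached and so replaces steps 5 to 8. C-Acylation of 8 with (E)-3-ethoxyprop-2-enoyl chloride (MgCl2, Et3N, MeCN) would give diallyl 2-[(2E)-3-ethoxyprop-2-enoyl]malonate F5. Aqueous HCl in THF would hydrolyse its enol ether and lactonise it to allyl 4-hydroxy-2-oxo-2H-pyran-3-carboxylate F6, and TsCl/Et3N would give allyl 4-{[(4-methylphenyl)sulfonyl]oxy}-2-oxo-2H-pyran-3-carboxylate F7. Vinylic substitution of the sulfonate by the phenoxide of 7 (K2CO3, MeCN) would then give 14.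

Step 7. The phenoxide with two ortho substituents may add slowly, while base converts 11 by loss of HCl into an allenic malonate that oligomerises. The fallback sets out from 7 and returns at 12; it builds the enol ether on a less crowded acceptor and adds the second ester afterwards. Base-catalysed conjugate addition of 7 to allyl but-2-ynoate (K2CO3, DMF, 60 °C) would give allyl (2E)-3-[2-(allyloxy)-4-methyl-6-{[(triisopropylsilyl)oxy]methyl}phenoxy]but-2-enoate F8. γ-Deprotonation (LiN(i-Pr)2, THF, −78 °C) and α-acylation of the dienolate with allyl chloroformate, followed by return of the double bond into conjugation, would give 12.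

**Further compounds**

F1 | step 11 | ethyl (2S)-2-hydroxy-4-methylpentanoate | CC(C)C[C@H](O)C(=O)OCC
F2 | step 11 | ethyl (2S)-2-{[tert-butyl(dimethyl)silyl]oxy}-4-methylpentanoate | CC(C)C[C@H](O[Si](C)(C)C(C)(C)C)C(=O)OCC
F3 | step 11 | (3S)-3-{[tert-butyl(dimethyl)silyl]oxy}-5-methyl-1-[(triisopropylsilyl)oxy]hex-1-yne | CC(C)C[C@H](O[Si](C)(C)C(C)(C)C)C#CO[Si](C(C)C)(C(C)C)C(C)C
F4 | step 11 | allyl 6-[2-(allyloxy)-4-methyl-6-{[(triisopropylsilyl)oxy]methyl}phenoxy]-3-[(1S)-1-{[tert-butyl(dimethyl)silyl]oxy}-3-methylbutyl]-2-[(triisopropylsilyl)oxy]benzoate | C=CCOC(=O)c1c(O[Si](C(C)C)(C(C)C)C(C)C)c([C@@H](O[Si](C)(C)C(C)(C)C)CC(C)C)ccc1Oc1c(OCC=C)cc(C)cc1CO[Si](C(C)C)(C(C)C)C(C)C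
F5 | step 8 | diallyl 2-[(2E)-3-ethoxyprop-2-enoyl]malonate | CCO/C=C/C(=O)C(C(=O)OCC=C)C(=O)OCC=C
F6 | step 8 | allyl 4-hydroxy-2-oxo-2H-pyran-3-carboxylate | O=C1OC=CC(O)=C1C(=O)OCC=C
F7 | step 8 | allyl 4-{[(4-methylphenyl)sulfonyl]oxy}-2-oxo-2H-pyran-3-carboxylate | Cc1ccc(cc1)S(=O)(=O)OC1=C(C(=O)OCC=C)C(=O)OC=C1
F8 | step 7 | allyl (2E)-3-[2-(allyloxy)-4-methyl-6-{[(triisopropylsilyl)oxy]methyl}phenoxy]but-2-enoate | C/C(Oc1c(OCC=C)cc(C)cc1CO[Si](C(C)C)(C(C)C)C(C)C)=C\C(=O)OCC=C
A1 | direct plan | 2-(benzyloxy)-6-({[tert-butyl(dimethyl)silyl]oxy}methyl)-4-methylphenol | Cc1cc(CO[Si](C)(C)C(C)(C)C)c(O)c(OCc2ccccc2)c1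
A2 | direct plan | benzyl 6-fluoro-3-formyl-2-methoxybenzoate | COc1c(C=O)ccc(F)c1C(=O)OCc1ccccc1
A3 | direct plan | benzyl 6-[2-(benzyloxy)-6-({[tert-butyl(dimethyl)silyl]oxy}methyl)-4-methylphenoxy]-3-formyl-2-methoxybenzoate | COc1c(C=O)ccc(Oc2c(OCc3ccccc3)cc(C)cc2CO[Si](C)(C)C(C)(C)C)c1C(=O)OCc1ccccc1
A4 | direct plan | benzyl 6-[2-(benzyloxy)-6-({[tert-butyl(dimethyl)silyl]oxy}methyl)-4-methylphenoxy]-3-[(1S)-1-hydroxy-3-methylbut-3-en-1-yl]-2-methoxybenzoate | COc1c([C@@H](O)CC(C)=C)ccc(Oc2c(OCc3ccccc3)cc(C)cc2CO[Si](C)(C)C(C)(C)C)c1C(=O)OCc1ccccc1
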